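**Plan**

- Retrosynthesis, in order: three benzyl ethers come off; a carboxyl helper is removed from C3; the C2–C3 bond of ring B is cut as an oxidative union of two enolate carbons; the C4–naphthyl bond is cut as a rhodium-catalysed asymmetric 1,4-addition of a naphthylboronic acid to a coumarin.
- Enabling feature: C2 is the only enolisable carbon of the C1 aryl ketone. C3, while it carries the ester carbon left over from the coumarin lactone, is an enolate carbon too. Both hang on the adjacent ring-A carbons C8a and C4a, so they are 1,6 to each other and a two-electron oxidation closes the six-membered ring B.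
- Forward order: 6-hydroxycoumarin supplies ring A and a temporary lactone ring that carries C3/C4 and masks O5; a Fries shift adds C1/C2. 5-Methoxy-1-naphthol supplies the naphthalene as a boronic acid. The fragments are joined at C4, the lactone is opened, ring B is closed last, then the helper and the benzyl groups are removed.
- Stereochemistry: the single stereocentre C4 (S) is set by the (S)-SEGPHOS–rhodium arylation of the coumarin. It is never alpha to a carbonyl afterwards. The transient C3 centre is erased.

Key step: step 9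

Remark: atom numbers C1–C8a are those of the tetralone in the target (C1 = C=O, C4 = stereocentre); ring A is its dioxygenated benzene ring and ring B its ketone ring. 5-Methoxy-1-naphthol is taken as a catalogue compound.

**Route**

Step 1
Reactants: 1 6-hydroxy-2H-chromen-2-one (6-hydroxycoumarin)
Product: 2 2-oxo-2H-chromen-6-yl acetate
Conditions: Ac2O, pyridine, DMAP (cat.), CH2Cl2, rt
Reagents that add atoms: acetic anhydride CC(=O)OC(C)=O
Why: Base-catalysed O-acylation of a phenol (esterification) places on O6 the acetyl group that the next step moves onto the ring.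

Step 2
Reactants: 2 2-oxo-2H-chromen-6-yl acetate
Product: 3 5-acetyl-6-hydroxy-2H-chromen-2-one
Conditions: AlCl3 (3 equiv), neat, 150 °C; then ice/2 M HCl
Reagents that add atoms: none
Why: The Fries rearrangement should deliver the acyl group to C5, the more nucleophilic of the two positions ortho to O6 (next to the ring fusion, as in other electrophilic substitutions of 6-hydroxycoumarin), and chelation of the new ketone by the phenol drives it.

Step 3
Reactants: 3 5-acetyl-6-hydroxy-2H-chromen-2-one
Product: 4 5-acetyl-6-(benzyloxy)-2H-chromen-2-one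
Conditions: BnBr, K2CO3, DMF, 60 °C
Reagents that add atoms: benzyl bromide BrCc1ccccc1
Why: Williamson ether synthesis on the phenoxide protects the future C8 hydroxyl as a base-stable ether, and the lactone tolerates anhydrous carbonate.

Step 4
Reactants: 5 5-methoxynaphthalen-1-ol
Product: 6 4-bromo-5-methoxynaphthalen-1-ol
Conditions: NBS (1.0 equiv), MeCN, -20 to 0 °C, dark
Reagents that add atoms: N-bromosuccinimide O=C1CCC(=O)N1Br
Why: Electrophilic aromatic bromination should go para to the free hydroxyl (C4, peri to OMe) because OH is a stronger donor than OMe and the alpha position of a naphthol is the most reactive; one equivalent at low temperature avoids oxidation to the quinone.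

Step 5
Reactants: 6 4-bromo-5-methoxynaphthalen-1-ol
Product: 7 1-(benzyloxy)-4-bromo-5-methoxynaphthalene
Conditions: BnBr, K2CO3, DMF, rt
Reagents that add atoms: benzyl bromide BrCc1ccccc1
Why: Williamson ether synthesis protects the naphthol for the organolithium and enolate steps that follow.

Step 6
Reactants: 7 1-(benzyloxy)-4-bromo-5-methoxynaphthalene
Product: 10 [4-(benzyloxy)-8-methoxynaphthalen-1-yl]boronic acid, via aryllithium 8 (not isolated), via lithium aryl(triisopropoxy)borate 9 (not isolated)
Conditions: n-BuLi, THF, -78 °C; B(OiPr)3, -78 °C to rt; 1 M HCl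
Reagents that add atoms: triisopropyl borate CC(C)OB(OC(C)C)OC(C)C; water O
Why: Bromine–lithium exchange is faster than any attack on the benzyl ether and gives an aryllithium stabilised by the peri methoxy group, which is trapped by the borate and hydrolysed (lithiation–borylation).

Step 7
Reactants: 4 5-acetyl-6-(benzyloxy)-2H-chromen-2-one; 10 [4-(benzyloxy)-8-methoxynaphthalen-1-yl]boronic acid
Product: 11 (4S)-5-acetyl-6-(benzyloxy)-4-[4-(benzyloxy)-8-methoxynaphthalen-1-yl]-3,4-dihydro-2H-chromen-2-one
Conditions: Rh(acac)(C2H4)2 (3 mol %), (S)-SEGPHOS (3.3 mol %), 10 (3 equiv), dioxane/H2O 10:1, 60 °C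
Reagents that add atoms: none
Why: In this Hayashi–Miyaura 1,4-addition the aryl–rhodium species inserts the flat, s-trans-locked enoate of the coumarin and the (S)-SEGPHOS ligand selects the face of C3=C4 that gives the 4S centre, by analogy with the established sense of this ligand family on coumarins (the sense is to be confirmed, and the (R)-ligand used if it proves opposite).

Step 8
Reactants: 11 (4S)-5-acetyl-6-(benzyloxy)-4-[4-(benzyloxy)-8-methoxynaphthalen-1-yl]-3,4-dihydro-2H-chromen-2-one
Product: 13 methyl (3S)-3-[2-acetyl-3,6-bis(benzyloxy)phenyl]-3-[4-(benzyloxy)-8-methoxynaphthalen-1-yl]propanoate, via ring-opened phenol ester 12 (not isolated)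
Conditions: K2CO3, BnBr, MeOH/acetone 1:1, 55 °C
Reagents that add atoms: methanol CO; benzyl bromide BrCc1ccccc1
Why: Methanolysis of the aryl lactone and Williamson trapping of the freed phenoxide prevent relactonisation, and C4 is not acidic toward carbonate, so its configuration is kept.

Step 9
Reactants: 13 methyl (3S)-3-[2-acetyl-3,6-bis(benzyloxy)phenyl]-3-[4-(benzyloxy)-8-methoxynaphthalen-1-yl]propanoate
Product: 15 methyl (1S,2RS)-5,8-bis(benzyloxy)-1-[4-(benzyloxy)-8-methoxynaphthalen-1-yl]-4-oxo-1,2,3,4-tetrahydronaphthalene-2-carboxylate, via dilithium bis-enolate 14 (not isolated)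
Conditions: LDA (2.3 equiv), THF, -78 °C (inverse addition); Fe(acac)3 (2.2 equiv), THF, 0.01 M, -78 °C to rt; aq. NH4Cl
Reagents that add atoms: none
Why: Inverse addition to excess LDA turns both carbonyl groups into lithium enolates (14), which shields them from Claisen and aldol attack; Fe(acac)3 then takes one electron from the more electron-rich ester enolate to give a C3 alpha-ester radical that adds to the CH2 terminus (C2) of the neighbouring ketone enolate, and a second one-electron oxidation of the ketyl radical anion gives the 1,4-dicarbonyl unit. The closest known reaction type is the intramolecular oxidative heterocoupling of a ketone enolate with an ester or amide enolate by trivalent iron or divalent copper salts. Ring B closes in a 6-endo-trig mode onto the enolate C1=C2 bond, since attack at the unsubstituted C2 is the normal regiochemistry for addition to a 1-aryl enolate and the 5-exo alternative at C1 would leave an unstabilised primary radical. The new stereocentre C3 is set by approach of C2 anti to the naphthyl group on C4 (trans expected), but it is of no consequence because C3 becomes CH2 in step 11, and C4 is not alpha to either carbonyl and keeps its configuration. The step needs intramolecular cross-coupling in place of intermolecular dimerisation, which the 1,6-relationship of the two enolate carbons across C4a–C8a of ring A and high dilution secure, and it needs an oxidant too weak to touch the benzyloxy and methoxy arenes, which Fe(acac)3 is. Over-oxidation of 15 to a naphthol is limited by using only a slight excess of oxidant and quenching cold.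

Step 10
Reactants: 15 methyl (1S,2RS)-5,8-bis(benzyloxy)-1-[4-(benzyloxy)-8-methoxynaphthalen-1-yl]-4-oxo-1,2,3,4-tetrahydronaphthalene-2-carboxylate
Product: 16 (1S,2RS)-5,8-bis(benzyloxy)-1-[4-(benzyloxy)-8-methoxynaphthalen-1-yl]-4-oxo-1,2,3,4-tetrahydronaphthalene-2-carboxylic acid
Conditions: LiOH·H2O, THF/MeOH/H2O 3:1:1, 40 °C, argon; then 1 M HCl
Reagents that add atoms: lithium hydroxide [Li+].[OH-]
Why: Saponification of the methyl ester frees the carboxyl helper; epimerisation at C3 is irrelevant, the C4 hydrogen is far too weakly acidic for hydroxide, and exclusion of air prevents oxidative aromatisation of ring B.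

Step 11
Reactants: 16 (1S,2RS)-5,8-bis(benzyloxy)-1-[4-(benzyloxy)-8-methoxynaphthalen-1-yl]-4-oxo-1,2,3,4-tetrahydronaphthalene-2-carboxylic acid
Product: 18 (4S)-5,8-bis(benzyloxy)-4-[4-(benzyloxy)-8-methoxynaphthalen-1-yl]-3,4-dihydronaphthalen-1(2H)-one, via Barton ester 17 (not isolated)
Conditions: N-hydroxypyridine-2-thione, DCC, DMAP (cat.), CH2Cl2, dark, 0 °C to rt; then t-BuSH (20 equiv), hν (tungsten lamp), rt
Reagents that add atoms: none
Why: Barton reductive decarboxylation removes the helper carbon as CO2 through a C3 radical that the large excess of thiol should reduce before it can rearrange, which also erases the C3 stereocentre and leaves C4 untouched.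

Step 12
Reactants: 18 (4S)-5,8-bis(benzyloxy)-4-[4-(benzyloxy)-8-methoxynaphthalen-1-yl]-3,4-dihydronaphthalen-1(2H)-one
Product: 19 (4S)-5,8-dihydroxy-4-(4-hydroxy-8-methoxynaphthalen-1-yl)-3,4-dihydronaphthalen-1(2H)-one
Conditions: H2 (1 atm), 10 % Pd/C, EtOAc/MeOH, rt
Reagents that add atoms: none
Why: Catalytic hydrogenolysis cleaves the three aryl benzyl ethers under neutral, reducing conditions that should spare the methyl ether, the hindered aryl ketone and the C4 centre, and that protect the hydroquinone from air oxidation.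

**Compound list**

1 | 6-hydroxy-2H-chromen-2-one | O=C1C=Cc2cc(O)ccc2O1 | starting material
2 | 2-oxo-2H-chromen-6-yl acetate | CC(=O)Oc1ccc2OC(=O)C=Cc2c1 | intermediate
3 | 5-acetyl-6-hydroxy-2H-chromen-2-one | CC(=O)c1c(O)ccc2OC(=O)C=Cc12 | intermediate
4 | 5-acetyl-6-(benzyloxy)-2H-chromen-2-one | CC(=O)c1c(OCc3ccccc3)ccc2OC(=O)C=Cc12 | intermediate
5 | 5-methoxynaphthalen-1-ol | COc1cccc2c(O)cccc12 | starting material
6 | 4-bromo-5-methoxynaphthalen-1-ol | COc1cccc2c(O)ccc(Br)c12 | intermediate
7 | 1-(benzyloxy)-4-bromo-5-methoxynaphthalene | COc1cccc2c(OCc3ccccc3)ccc(Br)c12 | intermediate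
8 | [4-(benzyloxy)-8-methoxynaphthalen-1-yl]lithium | COc1cccc2c(OCc3ccccc3)ccc([Li])c12 | intermediate (not isolated)
9 | lithium [4-(benzyloxy)-8-methoxynaphthalen-1-yl]tri(propan-2-yloxy)borate | [Li+].COc1cccc2c(OCc3ccccc3)ccc([B-](OC(C)C)(OC(C)C)OC(C)C)c12 | intermediate (not isolated)
10 | [4-(benzyloxy)-8-methoxynaphthalen-1-yl]boronic acid | COc1cccc2c(OCc3ccccc3)ccc(B(O)O)c12 | intermediate
11 | (4S)-5-acetyl-6-(benzyloxy)-4-[4-(benzyloxy)-8-methoxynaphthalen-1-yl]-3,4-dihydro-2H-chromen-2-one | COc1cccc2c(OCc5ccccc5)ccc([C@@H]3CC(=O)Oc4ccc(OCc6ccccc6)c(C(C)=O)c43)c12 | intermediate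
12 | methyl (3S)-3-[2-acetyl-3-(benzyloxy)-6-hydroxyphenyl]-3-[4-(benzyloxy)-8-methoxynaphthalen-1-yl]propanoate (present as its potassium phenoxide) | COc1cccc2c(OCc5ccccc5)ccc([C@H](CC(=O)OC)c4c(O)ccc(OCc6ccccc6)c4C(C)=O)c12 | intermediate (not isolated)
13 | methyl (3S)-3-[2-acetyl-3,6-bis(benzyloxy)phenyl]-3-[4-(benzyloxy)-8-methoxynaphthalen-1-yl]propanoate | COc1cccc2c(OCc5ccccc5)ccc([C@H](CC(=O)OC)c4c(OCc7ccccc7)ccc(OCc6ccccc6)c4C(C)=O)c12 | intermediate
14 | dilithium bis-enolate of 13 (ketone enolate C1=C2, ester enolate at C3; C4 configuration as in 13) | COc1cccc2c(OCc5ccccc5)ccc([C@H](C=C(OC)O[Li])c4c(OCc7ccccc7)ccc(OCc6ccccc6)c4C(=C)O[Li])c12 | intermediate (not isolated)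
15 | methyl (1S,2RS)-5,8-bis(benzyloxy)-1-[4-(benzyloxy)-8-methoxynaphthalen-1-yl]-4-oxo-1,2,3,4-tetrahydronaphthalene-2-carboxylate (epimers at the ester carbon, trans expected to predominate) | COc1cccc2c(OCc5ccccc5)ccc([C@@H]3C(C(=O)OC)CC(=O)c4c(OCc6ccccc6)ccc(OCc7ccccc7)c43)c12 | intermediate
16 | (1S,2RS)-5,8-bis(benzyloxy)-1-[4-(benzyloxy)-8-methoxynaphthalen-1-yl]-4-oxo-1,2,3,4-tetrahydronaphthalene-2-carboxylic acid | COc1cccc2c(OCc5ccccc5)ccc([C@@H]3C(C(=O)O)CC(=O)c4c(OCc6ccccc6)ccc(OCc7ccccc7)c43)c12 | intermediate
17 | 2-thioxopyridin-1(2H)-yl ester of 16 (Barton ester) | COc1cccc2c(OCc5ccccc5)ccc([C@@H]3C(C(=O)ON8C=CC=CC8=S)CC(=O)c4c(OCc6ccccc6)ccc(OCc7ccccc7)c43)c12 | intermediate (not isolated)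
18 | (4S)-5,8-bis(benzyloxy)-4-[4-(benzyloxy)-8-methoxynaphthalen-1-yl]-3,4-dihydronaphthalen-1(2H)-one | COc1cccc2c(OCc5ccccc5)ccc([C@@H]3CCC(=O)c4c(OCc6ccccc6)ccc(OCc7ccccc7)c43)c12 | intermediate
19 | (4S)-5,8-dihydroxy-4-(4-hydroxy-8-methoxynaphthalen-1-yl)-3,4-dihydronaphthalen-1(2H)-one | COc1cccc2c(O)ccc([C@@H]3CCC(=O)c4c(O)ccc(O)c43)c12 | target

**Step count and risks**

Total steps: 12. Longest linear sequence: 9 (steps 1, 2, 3, 7, 8, 9, 10, 11, 12; the naphthalene branch, steps 4, 5, 6, then 7 to 12, is equally long).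

Steps most likely to fail:

Step 7. The arylrhodation may stall because both partners are congested at the reacting carbons (peri-acetyl on the coumarin, peri-methoxy on the naphthyl), so protodeboronation could outrun insertion. The fallback sets out from 4 and 10 and makes the C4–aryl bond at a flat sp2 carbon first. An oxidative Heck-type arylation (Pd(OAc)2, 1,10-phenanthroline, O2, DMF, 80 °C) should give 5-acetyl-6-(benzyloxy)-4-[4-(benzyloxy)-8-methoxynaphthalen-1-yl]-2H-chromen-2-one F1. The stereocentre is then created by delivery of the small hydride to C4 in a copper hydride asymmetric conjugate reduction (Cu(OAc)2, the DTBM-SEGPHOS enantiomer that gives 4S, diethoxymethylsilane, t-BuOH, toluene). This is run warm enough for rotation about the C4–naphthyl axis, and the doubly ortho-flanked acetyl group is expected to be hydrosilylated more slowly than the lactone enoate. The fallback comes back to the route at 11.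

Step 9. The second enolisation may be incomplete, which would allow Claisen closure to a seven-membered diketone, or the product enolate may be oxidised further with aromatisation of ring B. The fallback sets out from 13 and forms the same C2–C3 bond by a polar alkylation. Saponification (LiOH, THF/MeOH/H2O) gives (3S)-3-[2-acetyl-3,6-bis(benzyloxy)phenyl]-3-[4-(benzyloxy)-8-methoxynaphthalen-1-yl]propanoic acid F2. This is converted with N-hydroxypyridine-2-thione and DCC into its 2-thioxopyridin-1(2H)-yl ester F3 (not isolated), which is photolysed with iodoform to 1-{3,6-bis(benzyloxy)-2-[(1S)-1-[4-(benzyloxy)-8-methoxynaphthalen-1-yl]-2-iodoethyl]phenyl}ethan-1-one F4 (Barton decarboxylative iodination). LDA (1.1 equiv, THF, -78 to 0 °C) then forms the lithium enolate of the methyl ketone F5 (not isolated), which should close ring B by 6-(enolendo)-exo-tet C-alkylation. The fallback comes back to the route at 18, so steps 10 and 11 fall away.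

Step 11. The C3 radical may undergo a 1,2-shift of the naphthyl group from C4 before hydrogen transfer, which would scramble the skeleton. The fallback sets out from 16 and avoids a free radical at C3. Thioesterification (EtSH, DCC, DMAP, CH2Cl2) gives S-ethyl (1S,2RS)-5,8-bis(benzyloxy)-1-[4-(benzyloxy)-8-methoxynaphthalen-1-yl]-4-oxo-1,2,3,4-tetrahydronaphthalene-2-carbothioate F6. Fukuyama reduction (Et3SiH, 10 % Pd/C, acetone, rt) gives (1S,2RS)-5,8-bis(benzyloxy)-1-[4-(benzyloxy)-8-methoxynaphthalen-1-yl]-4-oxo-1,2,3,4-tetrahydronaphthalene-2-carbaldehyde F7. Tsuji–Wilkinson decarbonylation with stoichiometric RhCl(PPh3)3 (toluene, 110 °C) then replaces the formyl group by hydrogen through an acyl–rhodium hydride. The fallback comes back to the route at 18.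

**Further compounds**

F1 | step 7 | 5-acetyl-6-(benzyloxy)-4-[4-(benzyloxy)-8-methoxynaphthalen-1-yl]-2H-chromen-2-one | COc1cccc2c(OCc5ccccc5)ccc(C3=CC(=O)Oc4ccc(OCc6ccccc6)c(C(C)=O)c43)c12
F2 | step 9 | (3S)-3-[2-acetyl-3,6-bis(benzyloxy)phenyl]-3-[4-(benzyloxy)-8-methoxynaphthalen-1-yl]propanoic acid | COc1cccc2c(OCc5ccccc5)ccc([C@H](CC(=O)O)c4c(OCc7ccccc7)ccc(OCc6ccccc6)c4C(C)=O)c12
F3 | step 9 | 2-thioxopyridin-1(2H)-yl ester of F2 | COc1cccc2c(OCc5ccccc5)ccc([C@H](CC(=O)ON8C=CC=CC8=S)c4c(OCc7ccccc7)ccc(OCc6ccccc6)c4C(C)=O)c12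
F4 | step 9 | 1-{3,6-bis(benzyloxy)-2-[(1S)-1-[4-(benzyloxy)-8-methoxynaphthalen-1-yl]-2-iodoethyl]phenyl}ethan-1-one | COc1cccc2c(OCc5ccccc5)ccc([C@H](CI)c4c(OCc7ccccc7)ccc(OCc6ccccc6)c4C(C)=O)c12
F5 | step 9 | lithium enolate of the methyl ketone F4 | COc1cccc2c(OCc5ccccc5)ccc([C@H](CI)c4c(OCc7ccccc7)ccc(OCc6ccccc6)c4C(=C)O[Li])c12
F6 | step 11 | S-ethyl (1S,2RS)-5,8-bis(benzyloxy)-1-[4-(benzyloxy)-8-methoxynaphthalen-1-yl]-4-oxo-1,2,3,4-tetrahydronaphthalene-2-carbothioate | COc1cccc2c(OCc5ccccc5)ccc([C@@H]3C(C(=O)SCC)CC(=O)c4c(OCc6ccccc6)ccc(OCc7ccccc7)c43)c12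
F7 | step 11 | (1S,2RS)-5,8-bis(benzyloxy)-1-[4-(benzyloxy)-8-methoxynaphthalen-1-yl]-4-oxo-1,2,3,4-tetrahydronaphthalene-2-carbaldehyde | COc1cccc2c(OCc5ccccc5)ccc([C@@H]3C(C=O)CC(=O)c4c(OCc6ccccc6)ccc(OCc7ccccc7)c43)c12
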